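**Retrosynthetic overview**

1. Target 23 ⇒ bis(benzyl ether) 22 ⇒ bis(4-hydroxy-2-pyranone) 21 ⇒ α-truxillic diacid 16. Both pyranone rings come from the two carboxyl groups by γ-acylation of dioxinone 18 and acylketene ring closure; these rings are formed last.
2. 16 ⇒ bisphenol diester 14 ⇒ bis(1-nitrovinyl) diester 10 + two molecules of diene 11. A twofold Diels–Alder reaction and aromatisation builds each benzene ring on the carbon already bonded to the cyclobutane; these rings are formed second.
3. 10 ⇒ bis(nitromethyl) diester 7 + formaldehyde 8 ⇒ bis(iodomethyl) diester 6 ⇒ head-to-tail bis-lactone 4 ⇒ centrosymmetric half-ester 2 ⇒ dianhydride 1. The cyclobutane and all four stereocentres are purchased.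
4. Feature: cyclobutane C1–C4 carries pyranone C6 at C1 and C3 and phenol C1′ at C2 and C4. Each pyranone is cis to one aryl neighbour and trans to the other (1α,2α,3β,4β, centrosymmetric). This is the cis,trans,cis pattern of the four carboxyl carbons of 1.

Key step: step 7

Remark: the target is taken as the centrosymmetric, achiral head-to-tail (α-truxillate-type) cyclobutane, so the stereodescriptors in the SMILES are relative and no absolute stereocontrol is needed.

**Route**

Step 1
Reactants: 1 cyclobutane-1,2,3,4-tetracarboxylic 1,2:3,4-dianhydride (cis,trans,cis; anhydride rings on opposite faces)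
Product: 2 (1α,2α,3β,4β)-2,4-bis(methoxycarbonyl)cyclobutane-1,3-dicarboxylic acid
Conditions: MeOH, reflux; evaporate; fractional crystallisation (EtOAc)
Reagents that add atoms: methanol, CO
Why: Alcoholysis of a cyclic anhydride opens each ring once to one ester and one acid without touching a ring C–H, so both regioisomeric half-esters are expected and the centrosymmetric one (esters on C2 and C4, trans across the ring) is separated by crystallisation, any carried-over chiral regioisomer being removed at the non-polar bis-lactone 4.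

Step 2
Reactants: 2 (1α,2α,3β,4β)-2,4-bis(methoxycarbonyl)cyclobutane-1,3-dicarboxylic acid
Product: 4 anti head-to-tail bis-γ-lactone 4,9-dioxatricyclo[5.3.0.0(2,6)]decane-3,8-dione, via diol diester 3 (not isolated)
Conditions: BH3·THF (3 equiv), THF, −10 °C → rt; MeOH quench; then p-TsOH·H2O (cat.), toluene, 80 °C
Reagents that add atoms: none
Why: Borane reduces carboxylic acids chemoselectively in the presence of esters, and each new hydroxymethyl group has a cis ester on the neighbouring ring carbon and closes by acid-catalysed lactonisation to a cis-fused γ-lactone, with no stereocentre involved.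

Step 3
Reactants: 4 anti head-to-tail bis-γ-lactone
Product: 6 dimethyl (1α,2α,3β,4β)-2,4-bis(iodomethyl)cyclobutane-1,3-dicarboxylate, via bis(trimethylsilyl ester) 5 (not isolated)
Conditions: Me3SiI (3 equiv), CHCl3, 50 °C; then MeOH, rt
Reagents that add atoms: iodotrimethylsilane, C[Si](C)(C)I; methanol, CO
Why: Silyl-assisted lactone cleavage, in which Me3SiI silylates the carbonyl oxygen and iodide opens the O–CH2 bond by SN2 at the primary carbon, followed by methanolysis of the silyl esters and Fischer esterification by the HI formed from excess reagent, excess methanol drawing the iodo acid to the methyl ester.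

Step 4
Reactants: 6 dimethyl (1α,2α,3β,4β)-2,4-bis(iodomethyl)cyclobutane-1,3-dicarboxylate
Product: 7 dimethyl (1α,2α,3β,4β)-2,4-bis(nitromethyl)cyclobutane-1,3-dicarboxylate
Conditions: NaNO2 (4 equiv), phloroglucinol, urea, DMF, rt
Reagents that add atoms: sodium nitrite, [Na+].[O-]N=O
Why: Kornblum reaction (SN2 of a primary iodide by nitrite through nitrogen in a dipolar aprotic solvent), with phloroglucinol trapping the alkyl nitrite by-product before it nitrosates the nitroalkane; the substituted carbon is exocyclic, so the ring configuration is unaffected.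

Step 5
Reactants: 7 dimethyl (1α,2α,3β,4β)-2,4-bis(nitromethyl)cyclobutane-1,3-dicarboxylate; 8 formaldehyde (used as paraformaldehyde, 2.2 equiv)
Product: 9 dimethyl (1α,2α,3β,4β)-2,4-bis(2-hydroxy-1-nitroethyl)cyclobutane-1,3-dicarboxylate (mixture of epimers at the two nitro-bearing carbons)
Conditions: (CH2O)n, KF (0.1 equiv), i-PrOH, rt
Reagents that add atoms: none
Why: Henry (nitroaldol) reaction of a primary nitroalkane with formaldehyde under catalytic fluoride, which should stop at mono-addition because a second addition would create a quaternary carbon next to the ring; the two new nitro-bearing stereocentres are formed without control and are removed in step 6, and the weak base neither enolises the esters nor promotes δ-lactonisation.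

Step 6
Reactants: 9 dimethyl (1α,2α,3β,4β)-2,4-bis(2-hydroxy-1-nitroethyl)cyclobutane-1,3-dicarboxylate
Product: 10 dimethyl (1α,2α,3β,4β)-2,4-bis(1-nitroethenyl)cyclobutane-1,3-dicarboxylate
Conditions: DCC (2.4 equiv), CuCl (cat.), Et2O, rt; filter, keep cold, use at once
Reagents that add atoms: none
Why: Nitroaldol dehydration by copper-catalysed addition of the primary alcohol to the carbodiimide and loss of dicyclohexylurea with the acidic hydrogen α to the nitro group, under neutral conditions without amine base so that the allylic ring C–H γ to the nitro group is not deprotonated and the ring configuration is kept.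

Step 7
Reactants: 10 dimethyl (1α,2α,3β,4β)-2,4-bis(1-nitroethenyl)cyclobutane-1,3-dicarboxylate; 11 (E)-1-methoxy-3-(trimethylsilyloxy)buta-1,3-diene (5 equiv)
Product: 14 dimethyl (1α,2α,3β,4β)-2,4-bis(4-hydroxyphenyl)cyclobutane-1,3-dicarboxylate (dimethyl 4,4'-dihydroxy-α-truxillate), via twofold cycloadduct 12 (not isolated), via bis(nitrocyclohexenone) 13 (not isolated)
Conditions: toluene, 2,6-di-tert-butyl-4-methylphenol (cat.), rt → 80 °C; then aq. H2NSO3H, THF, rt → 50 °C
Reagents that add atoms: none
Why: Each 1-nitrovinyl group is a polarised dienophile: the nucleophilic CH2 terminus (C4) of the diene bonds to the unsubstituted CH2 carbon of the nitroalkene and the methoxy-bearing C1 bonds to the nitro-bearing carbon in an asynchronous concerted [4+2] cycloaddition, so each six-membered ring is closed by two C–C bonds in one event; this is the normal-demand Diels–Alder reaction of a nitroalkene with a 1-methoxy-3-silyloxydiene, the nitroalkene serving as an alkyne equivalent. Aqueous acid then hydrolyses the silyl enol ether and eliminates methanol (E1cB) to the 4-nitrocyclohex-2-enone 13, whose dienol lets the tertiary allylic nitro group ionise to a cyclohexadienyl (arenium) cation that loses a proton from its ring CH2, a net loss of HNO2, after which the dienone tautomerises to the phenol. The regiochemistry, fixed by the large terminal coefficients of the diene HOMO at C4 and of the nitroalkene LUMO at CH2, places the oxygen para to the cyclobutane carbon. No stereocentre remains in the new rings, since the C–NO2 and C–OMe centres of 12 form as mixtures and are destroyed on aromatisation, and no bond to a cyclobutane carbon is made or broken, so the purchased configuration is carried through. The selectivity needed is loss of HNO2 into the new ring and not toward the cyclobutane C–H, which is secured because only the ring proton loss gives an arene whereas the alternative gives a strained, hindered exocyclic cyclobutylidene; sulfamic acid destroys the nitrous acid before it can nitrosate the new phenol.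

Step 8
Reactants: 14 dimethyl (1α,2α,3β,4β)-2,4-bis(4-hydroxyphenyl)cyclobutane-1,3-dicarboxylate
Product: 15 dimethyl (1α,2α,3β,4β)-2,4-bis[4-(benzyloxy)phenyl]cyclobutane-1,3-dicarboxylate
Conditions: BnBr (2.4 equiv), K2CO3, DMF, rt
Reagents that add atoms: benzyl bromide, BrCc1ccccc1
Why: Williamson ether synthesis on the phenoxides, K2CO3 being too weak a base to enolise the esters.

Step 9
Reactants: 15 dimethyl (1α,2α,3β,4β)-2,4-bis[4-(benzyloxy)phenyl]cyclobutane-1,3-dicarboxylate
Product: 16 (1α,2α,3β,4β)-2,4-bis[4-(benzyloxy)phenyl]cyclobutane-1,3-dicarboxylic acid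
Conditions: LiOH·H2O, THF–MeOH–H2O, rt → 40 °C; then 1 M HCl
Reagents that add atoms: lithium hydroxide, [Li+].[OH-]
Why: Ester saponification by acyl–oxygen cleavage near room temperature, where hydroxide attack at the carbonyl is faster than enolisation, so the α-truxillate configuration should be retained.

Step 10
Reactants: 16 (1α,2α,3β,4β)-2,4-bis[4-(benzyloxy)phenyl]cyclobutane-1,3-dicarboxylic acid
Product: 17 bis(N-acylimidazole) of 16, [(1α,2α,3β,4β)-2,4-bis(4-benzyloxyphenyl)cyclobutane-1,3-diyl]bis(1H-imidazol-1-ylmethanone)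
Conditions: 1,1'-carbonyldiimidazole (2.4 equiv), THF, rt; evaporate, use crude
Reagents that add atoms: 1,1'-carbonyldiimidazole, O=C(n1ccnc1)n1ccnc1
Why: Activation of the carboxylic acids as N-acylimidazoles with loss of CO2 and imidazole under neutral conditions, the trans-1,3 acids being unable to form a cyclic anhydride.

Step 11
Reactants: 17 bis(N-acylimidazole); 18 2,2,6-trimethyl-4H-1,3-dioxin-4-one (5 equiv)
Product: 19 bis(β-keto dioxinone), in which each cyclobutane C1/C3 carries C(=O)CH2 bonded to C6 of a 2,2-dimethyl-4H-1,3-dioxin-4-one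
Conditions: 18, LiN(SiMe3)2 (5 equiv), THF, −78 °C; add 17, −78 → −40 °C; AcOH quench
Reagents that add atoms: none
Why: Vinylogous Claisen-type γ-C-acylation of the lithium dienolate of the dioxinone by an N-acylimidazole, in which the excess dienolate deprotonates the acidic CH2 between the two carbonyl groups of the product, so that over-addition is blocked and enolisation is kept away from the ring C–H, while acyl substitution at −78 °C is faster than enolisation of the acylimidazole.

Step 12
Reactants: 19 bis(β-keto dioxinone)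
Product: 21 6,6'-[(1α,2α,3β,4β)-2,4-bis(4-benzyloxyphenyl)cyclobutane-1,3-diyl]bis(4-hydroxy-2H-pyran-2-one), via bis(acylketene) 20 (not isolated)
Conditions: toluene, 110 °C
Reagents that add atoms: none
Why: Thermal retro-[4+2] fragmentation of each dioxinone releases acetone and an acylketene, which is trapped intramolecularly by the enol oxygen of the ketone on the cyclobutane to close the six-membered 4-hydroxy-2-pyranone ring under neutral conditions.

Step 13
Reactants: 21 6,6'-[(1α,2α,3β,4β)-2,4-bis(4-benzyloxyphenyl)cyclobutane-1,3-diyl]bis(4-hydroxy-2H-pyran-2-one)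
Product: 22 6,6'-[(1α,2α,3β,4β)-2,4-bis(4-benzyloxyphenyl)cyclobutane-1,3-diyl]bis(4-methoxy-2H-pyran-2-one)
Conditions: Me2SO4 (2.5 equiv), K2CO3, acetone, rt → 50 °C
Reagents that add atoms: dimethyl sulfate, COS(=O)(=O)OC
Why: O-Alkylation of the vinylogous acid with dimethyl sulfate and K2CO3 in acetone, conditions that favour the 4-methoxy-2-pyranone over the 2-methoxy-4-pyranone regioisomer and are too mild to deprotonate the ring C–H.

Step 14
Reactants: 22 6,6'-[(1α,2α,3β,4β)-2,4-bis(4-benzyloxyphenyl)cyclobutane-1,3-diyl]bis(4-methoxy-2H-pyran-2-one)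
Product: 23 6,6'-[(1α,2α,3β,4β)-2,4-bis(4-hydroxyphenyl)cyclobutane-1,3-diyl]bis(4-methoxy-2H-pyran-2-one) (target)
Conditions: H2 (1 atm), 10% Pd/C, EtOAc–MeOH, rt; stop after uptake of two equivalents of H2
Reagents that add atoms: none
Why: Hydrogenolysis of benzyl aryl ethers over palladium, which is expected to be faster than reduction of the trisubstituted, donor-substituted C5–C6 double bond of the 4-methoxy-2-pyranone.

**Compound list**

1 | cyclobutane-1,2,3,4-tetracarboxylic 1,2:3,4-dianhydride (cis,trans,cis) | O=C3[C@H]1[C@H](C(=O)O4)[C@H](C4=O)[C@H]1C(=O)O3 | starting material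
2 | (1α,2α,3β,4β)-2,4-bis(methoxycarbonyl)cyclobutane-1,3-dicarboxylic acid | COC(=O)[C@H]1[C@H](C(=O)O)[C@H](C(=O)OC)[C@H]1C(=O)O | intermediate
3 | dimethyl (1α,2α,3β,4β)-2,4-bis(hydroxymethyl)cyclobutane-1,3-dicarboxylate | COC(=O)[C@H]1[C@H](CO)[C@H](C(=O)OC)[C@H]1CO | intermediate
4 | anti head-to-tail bis-γ-lactone, 4,9-dioxatricyclo[5.3.0.0(2,6)]decane-3,8-dione | O=C3[C@H]1[C@H](CO4)[C@H](C4=O)[C@H]1CO3 | intermediate
5 | bis(trimethylsilyl) (1α,2α,3β,4β)-2,4-bis(iodomethyl)cyclobutane-1,3-dicarboxylate | C[Si](C)(C)OC(=O)[C@H]1[C@H](CI)[C@H](C(=O)O[Si](C)(C)C)[C@H]1CI | intermediate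
6 | dimethyl (1α,2α,3β,4β)-2,4-bis(iodomethyl)cyclobutane-1,3-dicarboxylate | COC(=O)[C@H]1[C@H](CI)[C@H](C(=O)OC)[C@H]1CI | intermediate
7 | dimethyl (1α,2α,3β,4β)-2,4-bis(nitromethyl)cyclobutane-1,3-dicarboxylate | COC(=O)[C@H]1[C@H](C[N+](=O)[O-])[C@H](C(=O)OC)[C@H]1C[N+](=O)[O-] | intermediate
8 | formaldehyde | C=O | starting material
9 | dimethyl (1α,2α,3β,4β)-2,4-bis(2-hydroxy-1-nitroethyl)cyclobutane-1,3-dicarboxylate (epimers at the nitro carbons) | COC(=O)[C@H]1[C@H](C(CO)[N+](=O)[O-])[C@H](C(=O)OC)[C@H]1C(CO)[N+](=O)[O-] | intermediate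
10 | dimethyl (1α,2α,3β,4β)-2,4-bis(1-nitroethenyl)cyclobutane-1,3-dicarboxylate | COC(=O)[C@H]1[C@H](C(=C)[N+](=O)[O-])[C@H](C(=O)OC)[C@H]1C(=C)[N+](=O)[O-] | intermediate
11 | (E)-1-methoxy-3-(trimethylsilyloxy)buta-1,3-diene | CO/C=C/C(=C)O[Si](C)(C)C | starting material
12 | dimethyl (1α,2α,3β,4β)-2,4-bis[2-methoxy-1-nitro-4-(trimethylsilyloxy)cyclohex-3-en-1-yl]cyclobutane-1,3-dicarboxylate (mixture at the cyclohexene centres) | COC(=O)[C@H]1[C@H](C2(CCC(O[Si](C)(C)C)=CC2OC)[N+](=O)[O-])[C@H](C(=O)OC)[C@H]1C3(CCC(O[Si](C)(C)C)=CC3OC)[N+](=O)[O-] | intermediate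
13 | dimethyl (1α,2α,3β,4β)-2,4-bis(1-nitro-4-oxocyclohex-2-en-1-yl)cyclobutane-1,3-dicarboxylate (mixture at the nitro carbons) | COC(=O)[C@H]1[C@H](C2(C=CC(=O)CC2)[N+](=O)[O-])[C@H](C(=O)OC)[C@H]1C3(C=CC(=O)CC3)[N+](=O)[O-] | intermediate
14 | dimethyl (1α,2α,3β,4β)-2,4-bis(4-hydroxyphenyl)cyclobutane-1,3-dicarboxylate | COC(=O)[C@H]1[C@H](c2ccc(O)cc2)[C@H](C(=O)OC)[C@H]1c1ccc(O)cc1 | intermediate
15 | dimethyl (1α,2α,3β,4β)-2,4-bis[4-(benzyloxy)phenyl]cyclobutane-1,3-dicarboxylate | COC(=O)[C@H]1[C@H](c2ccc(OCc3ccccc3)cc2)[C@H](C(=O)OC)[C@H]1c1ccc(OCc2ccccc2)cc1 | intermediate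
16 | (1α,2α,3β,4β)-2,4-bis[4-(benzyloxy)phenyl]cyclobutane-1,3-dicarboxylic acid | OC(=O)[C@H]1[C@H](c2ccc(OCc3ccccc3)cc2)[C@H](C(=O)O)[C@H]1c1ccc(OCc2ccccc2)cc1 | intermediate
17 | [(1α,2α,3β,4β)-2,4-bis(4-benzyloxyphenyl)cyclobutane-1,3-diyl]bis(1H-imidazol-1-ylmethanone) | O=C(n2ccnc2)[C@H]1[C@H](c2ccc(OCc3ccccc3)cc2)[C@H](C(=O)n2ccnc2)[C@H]1c1ccc(OCc2ccccc2)cc1 | intermediate
18 | 2,2,6-trimethyl-4H-1,3-dioxin-4-one | CC1=CC(=O)OC(C)(C)O1 | starting material
19 | 6,6'-{[(1α,2α,3β,4β)-2,4-bis(4-benzyloxyphenyl)cyclobutane-1,3-diyl]bis(2-oxoethane-2,1-diyl)}bis(2,2-dimethyl-4H-1,3-dioxin-4-one) | CC2(C)OC(=O)C=C(CC(=O)[C@H]1[C@H](c3ccc(OCc4ccccc4)cc3)[C@H](C(=O)CC3=CC(=O)OC(C)(C)O3)[C@H]1c1ccc(OCc3ccccc3)cc1)O2 | intermediate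
20 | (1α,2α,3β,4β)-2,4-bis(4-benzyloxyphenyl)-1,3-bis(3,5-dioxopent-4-enoyl)cyclobutane (bis-acylketene) | O=C=CC(=O)CC(=O)[C@H]1[C@H](c2ccc(OCc3ccccc3)cc2)[C@H](C(=O)CC(=O)C=C=O)[C@H]1c1ccc(OCc2ccccc2)cc1 | intermediate
21 | 6,6'-[(1α,2α,3β,4β)-2,4-bis(4-benzyloxyphenyl)cyclobutane-1,3-diyl]bis(4-hydroxy-2H-pyran-2-one) | Oc1cc(=O)oc([C@H]2[C@H](c3ccc(OCc4ccccc4)cc3)[C@H](c3cc(O)cc(=O)o3)[C@H]2c2ccc(OCc3ccccc3)cc2)c1 | intermediate
22 | 6,6'-[(1α,2α,3β,4β)-2,4-bis(4-benzyloxyphenyl)cyclobutane-1,3-diyl]bis(4-methoxy-2H-pyran-2-one) | COc1cc(=O)oc([C@H]2[C@H](c3ccc(OCc4ccccc4)cc3)[C@H](c3cc(OC)cc(=O)o3)[C@H]2c2ccc(OCc3ccccc3)cc2)c1 | intermediate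
23 | 6,6'-[(1α,2α,3β,4β)-2,4-bis(4-hydroxyphenyl)cyclobutane-1,3-diyl]bis(4-methoxy-2H-pyran-2-one) | COc1cc(=O)oc([C@H]2[C@H](c3ccc(O)cc3)[C@H](c3cc(OC)cc(=O)o3)[C@H]2c2ccc(O)cc2)c1 | target

**Step count and risks**

Total step count: 14. Longest linear sequence: 14 steps, from 1 to 23.

Steps most likely to fail:

1. Step 7. The nitroalkene may polymerise before it is trapped, or ring closure at the hindered nitro-bearing carbon may be slow. The most probable failure is that loss of nitrous acid from the tertiary nitro centre is reluctant, so the sequence stalls at the nitrocyclohexenone stage or is diverted to ring nitrosation. The fallback sets out from 13, isolated after a short hydrolysis of the cycloadduct with dilute HCl in THF at 0 °C. Radical denitration with Bu3SnH and azobisisobutyronitrile in toluene at 80 °C, the tin hydride kept concentrated so that hydrogen transfer is faster than opening of the cyclobutylcarbinyl radical, should give dimethyl (1α,2α,3β,4β)-2,4-bis(4-oxocyclohex-2-en-1-yl)cyclobutane-1,3-dicarboxylate F1. Catalytic aerobic dehydrogenation of both cyclohexenones (Pd(OCOCF3)2, 2-(dimethylamino)pyridine, TsOH, O2, DMSO, 80 °C) should then give the phenols, returning to the route at 14.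

2. Step 4. Nitrite may alkylate on oxygen, giving the nitrite ester and then the alcohol, which relactonises toward 4. Elimination to the exocyclic alkene and an incomplete second substitution at the β-branched iodide may also lower the conversion. The fallback sets out from 6. Substitution with NaN3 in DMF at rt should give dimethyl (1α,2α,3β,4β)-2,4-bis(azidomethyl)cyclobutane-1,3-dicarboxylate F2. A Staudinger reaction with PPh3 in dry THF at rt should give the bis(triphenylphosphine imide) F3. Ozonolysis of the phosphine imide in CH2Cl2 at −78 °C, a known oxidation of the P=N unit to a nitro group, should give the nitro compound, returning to the route at 7.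

3. Step 6. The doubly 1,1-disubstituted nitroalkene may polymerise or isomerise at the allylic ring C–H during dehydration, filtration and concentration. The fallback sets out from 9. Acetylation with Ac2O and catalytic TsOH in CH2Cl2 at rt should give the storable dimethyl (1α,2α,3β,4β)-2,4-bis(2-acetoxy-1-nitroethyl)cyclobutane-1,3-dicarboxylate F4. This is heated with powdered anhydrous Na2CO3 in toluene at 40–60 °C in the presence of diene 11, so that β-elimination of acetate releases the nitroalkene slowly and it is consumed as it forms. The route is rejoined at 10, which is then not isolated, and continues to 14 as in step 7.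

**Further compounds**

F1 | step 7 | dimethyl (1α,2α,3β,4β)-2,4-bis(4-oxocyclohex-2-en-1-yl)cyclobutane-1,3-dicarboxylate | COC(=O)[C@H]1[C@H](C2C=CC(=O)CC2)[C@H](C(=O)OC)[C@H]1C3C=CC(=O)CC3
F2 | step 4 | dimethyl (1α,2α,3β,4β)-2,4-bis(azidomethyl)cyclobutane-1,3-dicarboxylate | COC(=O)[C@H]1[C@H](CN=[N+]=[N-])[C@H](C(=O)OC)[C@H]1CN=[N+]=[N-]
F3 | step 4 | dimethyl (1α,2α,3β,4β)-2,4-bis[(triphenylphosphoranylidene)aminomethyl]cyclobutane-1,3-dicarboxylate | COC(=O)[C@H]1[C@H](CN=P(c2ccccc2)(c2ccccc2)c2ccccc2)[C@H](C(=O)OC)[C@H]1CN=P(c1ccccc1)(c1ccccc1)c1ccccc1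
F4 | step 6 | dimethyl (1α,2α,3β,4β)-2,4-bis(2-acetoxy-1-nitroethyl)cyclobutane-1,3-dicarboxylate | COC(=O)[C@H]1[C@H](C(COC(C)=O)[N+](=O)[O-])[C@H](C(=O)OC)[C@H]1C(COC(C)=O)[N+](=O)[O-]
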